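Readings and results were generated by integration on assumed constants, noise included.

The vessel is a stirred flask of constant volume, and I read the earlier runs as substrate leaving by two exits. In elm the substrate charge exceeds the reagent charge, yet c(substrate) reads 0% at 30.0 s, while target ends at 42.5% in birch, 28.2% in maple and 18.5% in elm.

| flask | substrate | reagent | free catalyst | remark | time |
|---|---|---|---|---|---|
| maple | 0.10 M | 0.12 M | 0.14 mM | run made earlier |  |
| birch | 0.050 M | 0.12 M | 0.14 mM | run made earlier |  |
| elm | 0.20 M | 0.12 M | 0.14 mM | run made earlier |  |
| ochre | 0.10 M | 0.120 M | 0.14 mM | everything together at the start | 2.5 min |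
| blue | 0.10 M (fed, over 1.5 min) | 0.120 M | 0.14 mM | all else is in the flask from the start; the feed brings no volume worth counting | 2.5 min |
| teal | 0.10 M | 0.120 M (fed, over 1.5 min) | 0.14 mM | all else is in the flask from the start; the feed brings no volume worth counting | 2.5 min |

- maple (time / s: target / %, substrate / %): 12.0: 15.2, 12.0; 30.0: 24.9, 3.0; 60.0: 29.7, 1.7; 90.0: 28.2, 0
- birch (time / s: target / %, substrate / %): 12.0: 24.2, 17.1; 30.0: 38.8, 3.2; 60.0: 41.2, 0.7; 90.0: 42.5, 0
- elm (time / s: target / %, substrate / %): 12.0: 10.8, 7.0; 30.0: 17.3, 0; 60.0: 17.8, 1.8; 90.0: 18.5, 1.7

(readings scatter by 1 percentage point)



- which flask leads in amount of target, in percent of the substrate charged ("all alike" within 1.5 percentage points) (ochre / blue / teal / all alike)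
- how much target is there at the end, in percent of the substrate charged: ochre
- how much target is there at the end, in percent of the substrate charged: blue
- how much target is there at the end, in percent of the substrate charged: teal

I assumed a first-order exit to target competing with a second-order exit elsewhere. I named the c(substrate) at which they carry equal flow the crossover level; at any level c, the selectivity, the share going to target, is the crossover level over the crossover level plus c. On that assumption, a batch running down from c(substrate) = x crossover levels yields the logarithm of one plus x, divided by x. Maple's last two readings average 28.9%, which gives x = 7.23, so the crossover level reads 0.0138 M.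

But one run proves little. This level gives birch 42.3% and elm 18.9%, near their readings, so I kept it. Maple's 12.0 s reading then gives a first-order constant of 0.0531 s⁻¹.

Ochre repeats maple's charges, so I expected 28.9%. In blue, I reckoned that feed balanced against both exits would hold c(substrate) near 0.0115 M, a share of 54.7%. My objection was that blue, with that share, would use more reagent than maple did. If the target exit is first order in reagent, the crossover level sinks to about 0.0121 M, and I committed to 51.5%. My figure for teal rests on that same unproven order, since maple, birch and elm each held reagent at 0.12 M. With reagent rising steadily in teal, I reckoned 12.4% of target.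

The forecast put blue first with 54%, above my figure, ochre at 29% and teal at 9%, below mine, saying “starving it early lets self-reaction win”.

The flasks ended at 28.5% in ochre, 52.8% in blue and 10.4% in teal, so blue leads.

    substrate + intermediate → side product (k = 7.90 M⁻¹ s⁻¹)
    reagent + free catalyst + intermediate → free catalyst + target (k = 9900 M⁻² s⁻¹)
    free catalyst → spent catalyst (k = 3.40 × 10⁻⁵ s⁻¹)
    substrate + free catalyst ⇌ free catalyst + intermediate (K = 1.80, k = 1000 M⁻¹ s⁻¹)

At 1.25 min in blue, substrate and intermediate together stood at 0.0128 M, just below my crossover level of 0.0138 M, and target stood at 36.9% of the substrate charged against 33.6% side product. The target step has free catalyst among its partners, so for the neighbour of blue charged with 8.4 × 10⁻⁵ M I scaled the crossover level to 0.00829 M and reckoned a share of 38.3%, and that flask ended with 62.8% side product and 36.4% target.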